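**Retrosynthetic overview**
1. Feature: the seven-membered carbocycle (ring A: C1–C5–C6–C7–C8–C9–C10) holds the full carbon skeleton of (R)-carvone in C10(CH3)–C9(O)–C8H2–C7(C11/C12/C13), closed through C6 and C1. Only C5, between C1 and C6, is missing, so ring A is made by inserting one carbon into the carvone ring.
2. Endgame: C9–OH ⇐ silyl ether; C5 isobutyrate ⇐ anti opening of a C1–C5 epoxide; epoxide ⇐ C5 iodide; γ-lactone (ring B) ⇐ iodolactonization of the C11–C12 acrylic acid onto C5=C6.
3. Side chains: acrylic acid ⇐ allylic oxidation of isopropenyl; crotonyl ⇐ aldol condensation of a C1 acetyl group with acetaldehyde; C1 carbinol ⇐ 1-ethoxyvinyllithium + cyclohept-2-enone.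
4. Key disconnection: cyclohept-2-enone ⇐ siloxycyclopropane ⇐ kinetic C1=C6 silyl enol ether of the 3-silyloxy-dihydrocarvone + CH2 (C5) from CH2I2. C1–C5 and C5–C6 are made and C1–C6 is cut.
5. The trans C9–O/C10–CH3 pair ⇐ syn-hydroboration of cis-carveol locked as an iodo ether. Ring order: six-membered ring (carvone) → cyclopropane → ring A by enlargement → ring B.

Key step: step 8

Remark: α is the face of C10–CH3, C1–OH, C6–O and C7–C11, and β is the face of C9–O, C2 and C5–O (target: 1S,5S,6R,7S,9R,10S); protonation of a C1=C10 enolate, such as the one formed by reductive opening of carvone oxide, is expected to occur anti to the pseudoaxial C9 oxygen and leave C10–CH3 cis to C9–O, so the trans pair is set by syn-hydroboration instead.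

**Step 1**
Reactants: 1 (R)-(−)-carvone
Product: 2 (−)-cis-carveol, (1R,5R)-2-methyl-5-(prop-1-en-2-yl)cyclohex-2-en-1-ol (C1–OH α)
Conditions: NaBH4, CeCl3·7H2O, MeOH, −20 → 0 °C
Reagents that add atoms: none
Why: Luche reduction: the cerium-modified borohydride should attack the enone carbonyl 1,2 and axially on the half-chair that keeps the C7 isopropenyl group equatorial, which sets C1–OH α, cis to the isopropenyl group as step 2 requires.

**Step 2**
Reactants: 2 (−)-cis-carveol
Product: 3 iodo ether 7-(iodomethyl)-4,7-dimethyl-6-oxabicyclo[3.2.1]oct-3-ene (O bridges C1 and C11 on the α face; C11 epimers)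
Conditions: I2, NaHCO3, MeCN, 0 °C, dark
Reagents that add atoms: iodine, II
Why: Iodoetherification (5-exo, Markovnikov): iodonium formation is reversible at both alkenes but only the isopropenyl iodonium can be captured by the cis C1–OH at tertiary C11, so one operation should mask the hydroxyl and the alkene more prone to hydroboration and lock the ring in the chair with the C7 substituent axial, while the new centre C11 is destroyed again in step 5.

**Step 3**
Reactants: 3 iodo ether
Product: 5 exo alcohol 7-(iodomethyl)-4,7-dimethyl-6-oxabicyclo[3.2.1]octan-3-ol (C9–OH β; C10–CH3 α), via alkylborane 4 (not isolated)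
Conditions: BH3·THF, THF, 0 °C → rt; then NaOH, H2O2, 0 °C
Reagents that add atoms: hydrogen peroxide, OO
Why: Brown hydroboration–oxidation: H and B add syn, boron to the less substituted C9 and hydrogen to C10, from the exo (β) face because the O–C11 bridge with its endo substituent covers the α face, and oxidation with retention should give C9–OH β and C10–CH3 α, the trans pair with both groups equatorial.

**Step 4**
Reactants: 5 exo alcohol
Product: 6 tert-butyldimethylsilyl ether of 5
Conditions: TBSCl, imidazole, DMF, rt
Reagents that add atoms: tert-butyldimethylsilyl chloride, CC(C)(C)[Si](C)(C)Cl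
Why: Standard imidazole-promoted silylation of the unhindered equatorial secondary alcohol, the only free hydroxyl in 5.

**Step 5**
Reactants: 6 silylated iodo ether
Product: 7 3-(tert-butyldimethylsilyloxy)-2-methyl-5-(prop-1-en-2-yl)cyclohexan-1-ol (C1–OH α; C10–CH3 α; C9–OSi β; C7 isopropenyl α)
Conditions: Zn dust, NH4Cl, EtOH, 70 °C
Reagents that add atoms: none
Why: Boord-type reductive β-elimination: zinc inserts into the primary C–I bond and the organozinc expels the β-alkoxide, which should release the isopropenyl group and C1–OH together without touching C7, C9, C10 or the silyl ether.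

**Step 6**
Reactants: 7 cyclohexanol
Product: 8 (2S,3R,5R)-3-(tert-butyldimethylsilyloxy)-2-methyl-5-(prop-1-en-2-yl)cyclohexan-1-one
Conditions: Dess–Martin periodinane, CH2Cl2, 0 °C → rt
Reagents that add atoms: none
Why: Dess–Martin oxidation runs without base, so the ketone should form without enolization and the epimerizable C10 centre (CH3 trans to C9–O) is kept.

**Step 7**
Reactants: 8 silyloxy ketone
Product: 9 kinetic trimethylsilyl enol ether (C1=C6) of 8
Conditions: TMSCl, LDA (in situ quench), THF, −78 °C; cold NaHCO3 work-up
Reagents that add atoms: chlorotrimethylsilane, C[Si](C)(C)Cl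
Why: Kinetic enolate silylation: the hindered amide removes a proton from the less substituted C6H2 and not the tertiary C10–H, and trapping in situ prevents enolate equilibration, C10 epimerization and E1cB loss of the C9 silyloxy group.

**Step 8**
Reactants: 9 kinetic trimethylsilyl enol ether; 10 diiodomethane
Product: 14 (4R,6R,7S)-6-(tert-butyldimethylsilyloxy)-7-methyl-4-(prop-1-en-2-yl)cyclohept-2-en-1-one, via zinc carbenoid 11 (not isolated), via siloxycyclopropane 12 (not isolated), via β-chloro ketone 13 (not isolated)
Conditions: Et2Zn, CH2I2 (1.2 equiv each), toluene, 0 °C; aq. NH4Cl wash, crude 12; FeCl3 (2.3 equiv), pyridine, DMF, 0 °C → rt; extraction, crude 13; NaOAc, MeOH, 55 °C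
Reagents that add atoms: diiodomethane, ICI
Why: The zinc carbenoid 11 transfers CH2 (C5) in a concerted addition to the electron-rich C1=C6 enol ether, making C1–C5 and C5–C6 at once (Furukawa-modified Simmons–Smith cyclopropanation). FeCl3 (trivalent iron) then takes the place of silicon on the cyclopropanol oxygen and oxidizes it by one electron; the oxygen-centred radical cleaves the shared C1–C6 bond, the C6 radical abstracts chlorine from a second FeCl3, and acetate removes HCl from 13 by way of the C5 enolate, the whole being the Ito–Saegusa one-carbon ring expansion of cyclic silyl enol ethers. The three-membered ring closes by [2+1] cycloaddition, and ring A arises by enlargement of the six-membered ring (cleavage of the zero-atom bridge of the bicyclo[4.1.0]heptane), not by an end-to-end cyclization. No stereocentre of 14 is created: C1 and C6 of the cyclopropane become sp2 again, so the face of CH2 transfer does not matter, and C7, C9 and C10 pass through because none of them is enolized or ionized. The step needs regioselectivity (fixed in step 7 by deprotonation at C6H2), chemoselectivity for the enol ether over the isopropenyl alkene (the silyloxy alkene is far more nucleophilic toward the electrophilic carbenoid, and only a slight excess is used) and scission of the internal and not the external cyclopropane bond (secondary versus primary radical, relief of bicyclic strain). The weak base NaOAc is chosen so that C10–H is not exchanged and the β-silyloxy group at C9 is not eliminated.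

**Step 9**
Reactants: 14 cycloheptenone; 15 ethyl vinyl ether
Product: 18 α-hydroxy methyl ketone (C1: acetyl β; OH α; C5=C6 and isopropenyl intact), via 1-ethoxyvinyllithium 16 (not isolated), via enol ether adduct 17 (not isolated)
Conditions: 15, t-BuLi, THF, −78 → 0 °C; 14, −78 °C; then 1 M HCl, THF, 0 °C
Reagents that add atoms: ethyl vinyl ether, C=COCC; water, O
Why: 1,2-Addition of an acyl-anion equivalent (α-lithiated enol ether) followed by enol-ether hydrolysis: the hard organolithium attacks the carbonyl and not C6, and in the chair-like conformer of 14 with C10–CH3 and C9–OSi equatorial the pseudoaxial C7 isopropenyl group and H9 screen the α face of C1, so C2 should enter on the equatorial-type β trajectory trans to C10–CH3 (as with 2-methylcycloalkanones), setting C1 with OH α, after which dilute acid cleaves only the enol ether.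

**Step 10**
Reactants: 18 α-hydroxy methyl ketone; 19 acetaldehyde
Product: 21 aldol adduct with a C1 3-hydroxybutanoyl group (carbinol epimers), via dilithium enolate alkoxide 20 (not isolated)
Conditions: LDA (2.2 equiv), THF, −78 °C; CH3CHO, −78 °C; AcOH quench
Reagents that add atoms: acetaldehyde, CC=O
Why: Directed aldol addition of a kinetic lithium enolate: the first equivalent of base takes the C1–OH proton, C1 is quaternary so only the acetyl CH3 can be enolized, and the new carbinol centre is removed in step 11.

**Step 11**
Reactants: 21 aldol adduct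
Product: 23 (E)-but-2-enoyl carbinol (crotonyl β and OH α at C1), via mesylate 22 (not isolated)
Conditions: MsCl (1.2 equiv), Et3N (5 equiv), CH2Cl2, −20 °C → rt
Reagents that add atoms: none
Why: Mesylation of the secondary β-hydroxyl (the hindered tertiary α-ketol OH stays free) and E1cB elimination should give the conjugated enone with the thermodynamically preferred E geometry.

**Step 12**
Reactants: 23 crotonyl carbinol
Product: 25 enal (C7 carries C11(=C13H2)–C12HO), via allylic alcohol 24 (not isolated)
Conditions: SeO2 (0.4 equiv), t-BuOOH, CH2Cl2, 0 °C → rt; crude, Dess–Martin periodinane, CH2Cl2, 0 °C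
Reagents that add atoms: selenium dioxide (catalytic oxygen carrier), O=[Se]=O; tert-butyl hydroperoxide (terminal oxidant), CC(C)(C)OO
Why: Riley-type allylic oxidation (ene reaction, then [2,3]-sigmatropic shift): the isopropenyl alkene is the most electron-rich one (C5=C6 is deactivated by the oxygen and acyl groups on C1, and the enone is electron-poor) and allylic strain holds C7–H in the nodal plane of that alkene, so the CH3 group should react, and the Dess–Martin oxidation converges the alcohol and any aldehyde already formed to 25.

**Step 13**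
Reactants: 25 enal
Product: 26 acrylic acid (C7 carries C11(=C13H2)–C12O2H)
Conditions: NaClO2, NaH2PO4, 2-methyl-2-butene, t-BuOH/H2O, 0 °C → rt
Reagents that add atoms: sodium chlorite, [Na+].[O-]Cl=O
Why: Pinnick oxidation converts the 2-substituted acrolein into the acid under buffered conditions, with 2-methyl-2-butene scavenging HOCl so that the alkenes, the silyl ether and the α-ketol are left alone.

**Step 14**
Reactants: 26 acrylic acid
Product: 27 iodolactone (cis-fused α-methylene-γ-lactone; C6–O α; C5–I β)
Conditions: I2, NaHCO3, MeCN, 0 °C → rt, dark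
Reagents that add atoms: iodine, II
Why: Iodolactonization (5-exo, anti addition): the carboxylate is held on the α face by C7 and can only open the β-iodonium ion at C6, the carbon remote from the electron-withdrawing C1, which should close the cis-fused lactone (C6–O α) and place iodine β at C5, anti to C1–OH, while the acrylate and enone alkenes are too electron-poor to react with I2.

**Step 15**
Reactants: 27 iodolactone
Product: 28 C1–C5 α-epoxide (crotonyl β at C1; lactone unchanged)
Conditions: Ag2O, 4 Å MS, CH2Cl2, rt, dark
Reagents that add atoms: none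
Why: Halohydrin-to-epoxide closure (intramolecular SN2, 3-exo-tet): the α C1–OH is anti to the β C5–I, silver assists departure of iodide and the oxide takes the proton, so C5 is inverted in the absence of any nucleophilic base that could add to the α-methylene lactone.

**Step 16**
Reactants: 28 epoxide; 29 isobutyric acid
Product: 30 C9 silyl ether of the target (C5–O-isobutyryl β; C1–OH α)
Conditions: i-PrCO2H (10 equiv), i-PrCO2Cs (0.5 equiv), BHT, DMF, 70 °C
Reagents that add atoms: isobutyric acid, CC(C)C(=O)O
Why: Carboxylate opening of an epoxide (SN2, anti): C1 is fully substituted and α to the ketone, so the buffered isobutyrate should attack the secondary C5 from the β face with a second inversion, giving the β ester trans to both C1–OH and C6–O, and the non-acidic medium keeps the C9 silyl ether from attacking C5 across the ring and avoids acyl shift of the epoxy ketone.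

**Step 17**
Reactants: 30 silyl ether of the target
Product: 31 CNP0123946.1 (1S,5S,6R,7S,9R,10S)
Conditions: HF·pyridine, pyridine, THF, 0 °C → rt
Reagents that add atoms: none
Why: Fluoride-mediated desilylation in a slightly acidic medium removes the secondary silyl ether while avoiding the basic conditions that would cause acyl migration or conjugate addition to the α-methylene lactone and the enone.

**Compound list**
1 | (R)-(−)-carvone | O=C1C[C@H](C(C)=C)CC=C1C | starting material
2 | (−)-cis-carveol | O[C@@H]1C[C@H](C(C)=C)CC=C1C | intermediate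
3 | iodo ether, 7-(iodomethyl)-4,7-dimethyl-6-oxabicyclo[3.2.1]oct-3-ene (C11 epimers) | CC1=CC[C@@H]2C[C@H]1OC2(C)CI | intermediate
4 | C9 alkylborane from 3 (B β, H10 β) | C[C@H]1[C@H](B)C[C@@H]2C[C@H]1OC2(C)CI | intermediate
5 | exo alcohol (C9–OH β, C10–CH3 α) | C[C@H]1[C@H](O)C[C@@H]2C[C@H]1OC2(C)CI | intermediate
6 | TBS ether of 5 | C[C@H]1[C@H](O[Si](C)(C)C(C)(C)C)C[C@@H]2C[C@H]1OC2(C)CI | intermediate
7 | 3-silyloxy-2-methyl-5-isopropenylcyclohexanol (C1–OH α) | O[C@@H]1C[C@H](C(C)=C)C[C@@H](O[Si](C)(C)C(C)(C)C)[C@@H]1C | intermediate
8 | (2S,3R,5R)-3-(tert-butyldimethylsilyloxy)-2-methyl-5-(prop-1-en-2-yl)cyclohexan-1-one | O=C1C[C@H](C(C)=C)C[C@@H](O[Si](C)(C)C(C)(C)C)[C@@H]1C | intermediate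
9 | kinetic trimethylsilyl enol ether (C1=C6) | C[Si](C)(C)OC1=C[C@H](C(C)=C)C[C@@H](O[Si](C)(C)C(C)(C)C)[C@@H]1C | intermediate
10 | diiodomethane | ICI | starting material
11 | (iodomethyl)ethylzinc | CC[Zn]CI | intermediate
12 | siloxycyclopropane, 1-(trimethylsilyloxy)bicyclo[4.1.0]heptane (either cyclopropane face) | C[Si](C)(C)OC12CC1[C@H](C(C)=C)C[C@@H](O[Si](C)(C)C(C)(C)C)[C@@H]2C | intermediate
13 | 3-chlorocycloheptanone (Cl at C6, epimers) | O=C1CC(Cl)[C@H](C(C)=C)C[C@@H](O[Si](C)(C)C(C)(C)C)[C@@H]1C | intermediate
14 | (4R,6R,7S)-6-(tert-butyldimethylsilyloxy)-7-methyl-4-(prop-1-en-2-yl)cyclohept-2-en-1-one | O=C1C=C[C@H](C(C)=C)C[C@@H](O[Si](C)(C)C(C)(C)C)[C@@H]1C | intermediate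
15 | ethyl vinyl ether | C=COCC | starting material
16 | 1-ethoxyvinyllithium | [Li]C(=C)OCC | intermediate
17 | enol ether adduct (lithium alkoxide in the flask, drawn as the alcohol) | C=C(C)[C@@H]1C[C@@H](O[Si](C)(C)C(C)(C)C)[C@H](C)[C@@](O)(C(=C)OCC)C=C1 | intermediate
18 | α-hydroxy methyl ketone | C=C(C)[C@@H]1C[C@@H](O[Si](C)(C)C(C)(C)C)[C@H](C)[C@@](O)(C(C)=O)C=C1 | intermediate
19 | acetaldehyde | CC=O | starting material
20 | dilithium enolate alkoxide of 18 | C=C(C)[C@@H]1C[C@@H](O[Si](C)(C)C(C)(C)C)[C@H](C)[C@@](O[Li])(C(=C)O[Li])C=C1 | intermediate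
21 | aldol adduct (carbinol epimers) | C=C(C)[C@@H]1C[C@@H](O[Si](C)(C)C(C)(C)C)[C@H](C)[C@@](O)(C(=O)CC(C)O)C=C1 | intermediate
22 | mesylate of 21 | C=C(C)[C@@H]1C[C@@H](O[Si](C)(C)C(C)(C)C)[C@H](C)[C@@](O)(C(=O)CC(C)OS(C)(=O)=O)C=C1 | intermediate
23 | crotonyl carbinol | C=C(C)[C@@H]1C[C@@H](O[Si](C)(C)C(C)(C)C)[C@H](C)[C@@](O)(C(=O)/C=C/C)C=C1 | intermediate
24 | allylic alcohol | C=C(CO)[C@@H]1C[C@@H](O[Si](C)(C)C(C)(C)C)[C@H](C)[C@@](O)(C(=O)/C=C/C)C=C1 | intermediate
25 | enal | C=C(C=O)[C@@H]1C[C@@H](O[Si](C)(C)C(C)(C)C)[C@H](C)[C@@](O)(C(=O)/C=C/C)C=C1 | intermediate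
26 | acrylic acid | C=C(C(=O)O)[C@@H]1C[C@@H](O[Si](C)(C)C(C)(C)C)[C@H](C)[C@@](O)(C(=O)/C=C/C)C=C1 | intermediate
27 | iodolactone | C=C1C(=O)O[C@@H]2[C@H]1C[C@@H](O[Si](C)(C)C(C)(C)C)[C@H](C)[C@@](O)(C(=O)/C=C/C)[C@H]2I | intermediate
28 | C1–C5 α-epoxide | C=C1C(=O)O[C@@H]2[C@H]1C[C@@H](O[Si](C)(C)C(C)(C)C)[C@H](C)[C@]3(C(=O)/C=C/C)O[C@H]23 | intermediate
29 | isobutyric acid | CC(C)C(=O)O | starting material
30 | C9 TBS ether of the target | C=C1C(=O)O[C@@H]2[C@H]1C[C@@H](O[Si](C)(C)C(C)(C)C)[C@H](C)[C@@](O)(C(=O)/C=C/C)[C@H]2OC(=O)C(C)C | intermediate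
31 | CNP0123946.1 | C=C1C(=O)O[C@@H]2[C@H]1C[C@@H](O)[C@H](C)[C@@](O)(C(=O)/C=C/C)[C@H]2OC(=O)C(C)C | target

**Total step count:** 17. **Longest linear sequence:** 17 steps (1 → 31).

**Steps most likely to fail**

Step 16. The weak carboxylate nucleophile meets a hindered C5 that is inductively deactivated by C6–O. The opening may therefore be sluggish, and prolonged heating invites acyl shift of the epoxy ketone, transannular attack by the C9 oxygen or polymerization of the α-methylene lactone.
The fallback brings both oxygens in from the α face and inverts C5 afterwards. It sets out from acid 26. Hydrogen-bond-directed dihydroxylation (OsO4, TMEDA, CH2Cl2, −78 °C, reductive work-up) is steered by the α C1–OH to the α face of C5=C6, the only alkene that is not electron-poor, and should give the triol acid F5. Its C6–OH, cis to the C7 side chain, lactonizes to the C5-epimeric hydroxy lactone F6. A Mitsunobu reaction of F6 with 29 (PPh3, DIAD, toluene) inverts C5, and the syn C1–OH cannot interfere. The fallback comes back to the route at 30.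

Step 9. The facial selectivity at C1 rests on a conformational argument, so the organolithium may attack from the α face. It may also act as a base and trigger loss of the C9 silyloxy group.
The fallback reverses the order in which carbon and oxygen arrive at C1, so it helps when the α face proves to be the open one. It sets out from 14. Wittig olefination with the ylide from (1-methoxyethyl)triphenylphosphonium chloride (KHMDS, THF) should give the exocyclic methyl enol ether F4. Dimethyldioxirane (acetone, −78 → 0 °C) oxidizes this most electron-rich alkene from the open face, and the methoxy epoxide collapses on aqueous work-up with loss of methanol, placing OH on C1. The fallback comes back to the route at 18.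

Step 8. The isopropenyl group may be cyclopropanated in competition with the enol ether. The enol ether may be hydrolysed by zinc salts, the C9 silyl ether may be lost to FeCl3, and C10–H may be exchanged or the silyloxy group eliminated during the dehydrochlorination.
The fallback keeps the one-carbon enlargement between C1 and C6 but uses a 1,2-shift in place of a radical scission. It sets out from ketone 8. Trimethylsilyldiazomethane with BF3·OEt2 (CH2Cl2, −78 °C) adds to the carbonyl and the less substituted C6 migrates, giving the α-trimethylsilyl cycloheptanone F1. This is protodesilylated on silica or with dilute acid to the saturated cycloheptanone F2. Kinetic silylation (LDA, TMSCl, −78 °C) gives the C1=C5 enol silane F3, and Saegusa–Ito dehydrogenation with Pd(OAc)2 in MeCN installs C5=C6. The fallback comes back to the route at 14.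

**Further compounds**
F1 | step 8 | α-trimethylsilyl cycloheptanone (silyl at C5, epimers) | O=C1C([Si](C)(C)C)C[C@H](C(C)=C)C[C@@H](O[Si](C)(C)C(C)(C)C)[C@@H]1C
F2 | step 8 | saturated cycloheptanone | O=C1CC[C@H](C(C)=C)C[C@@H](O[Si](C)(C)C(C)(C)C)[C@@H]1C
F3 | step 8 | C1=C5 enol silane | C[Si](C)(C)OC1=CC[C@H](C(C)=C)C[C@@H](O[Si](C)(C)C(C)(C)C)[C@@H]1C
F4 | step 9 | exocyclic methyl enol ether (alkene isomers) | COC(C)=C1C=C[C@H](C(C)=C)C[C@@H](O[Si](C)(C)C(C)(C)C)[C@@H]1C
F5 | step 16 | triol acid (C5–OH α, C6–OH α) | C=C(C(=O)O)[C@@H]1C[C@@H](O[Si](C)(C)C(C)(C)C)[C@H](C)[C@@](O)(C(=O)/C=C/C)[C@H](O)[C@@H]1O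
F6 | step 16 | C5-epimeric hydroxy lactone (C5–OH α) | C=C1C(=O)O[C@@H]2[C@H]1C[C@@H](O[Si](C)(C)C(C)(C)C)[C@H](C)[C@@](O)(C(=O)/C=C/C)[C@@H]2O
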